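**Plan**

1. Retrosynthesis: the glyceride ester at C15 and the PMB ether are cut first. Ring B is a cyclohexene with its double bond at C8=C9, so the two σ-bonds one atom away from that alkene, the ring-fusion bond C5–C10 and C6–C7, are cut together as a retro-Diels–Alder. Ring A (C1–C4) is then the four-atom tether from diene terminus C10 to dienophile carbon C5 of an acyclic trienal; a formyl group on C6 is the activating helper, and quaternary C4 leaves the enal without γ-hydrogens.
2. The triene is cut at C9–C11 (Negishi coupling) and C10–C1 (carbocupration of methyl but-2-ynoate); C8 is the ester carbon, C7 and C17 come from MeMgBr.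
3. Forward: tether bromide → syn-carbocupration/iodination (fixes the C9=C10 geometry) → isopropenyl group → Negishi coupling with the C11–C15 chain → enal release → one intramolecular Diels–Alder reaction closes rings A and B → decarbonylation of the helper → saponification, glycerol esterification, PMB removal.
4. Stereochemistry: C13 is bought with (R)-methyl hydrogen 3-methylglutarate and glycerol C2 with (S)-solketal. C5 is set by an imidazolidinone catalyst, and C10 is relayed from C5 in the same event by the endo transition state and the diene geometry (trans fusion).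

Key step: step 11

Remark: C-numbers are labdane numbers of the target (decalin C1–C10, side chain C11–C16, C17 on C8, C18/C19 on C4, C20 on C10); ethyl 5-bromo-2,2-dimethylpentanoate and (R)-methyl hydrogen 3-methylglutarate are taken as catalogue compounds.

**Route**

Step 1
Reactants: 1 ethyl 5-bromo-2,2-dimethylpentanoate
Product: 2 5-bromo-2,2-dimethylpentanal
Conditions: DIBAL-H (1.05 equiv), CH2Cl2, −78 °C; Rochelle salt work-up
Reagents that add atoms: none
Why: DIBAL-H half-reduction of an ester: the tetrahedral aluminium acetal of the α-quaternary ester is stable at −78 °C and releases the aldehyde only on work-up, and the primary bromide is inert.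

Step 2
Reactants: 2 5-bromo-2,2-dimethylpentanal
Product: 3 (2E)-7-bromo-4,4-dimethylhept-2-enal
Conditions: Ph3P=CHCHO (1.2 equiv), toluene, 90 °C
Reagents that add atoms: (triphenylphosphoranylidene)acetaldehyde, O=CC=P(c1ccccc1)(c1ccccc1)c1ccccc1
Why: Wittig olefination with the stabilised formylmethylene ylide should give the (E)-enal and adds C6 plus the formyl helper carbon in one step; the non-enolisable aldehyde cannot self-condense.

Step 3
Reactants: 3 (2E)-7-bromo-4,4-dimethylhept-2-enal
Product: 4 (2E)-7-bromo-1,1-dimethoxy-4,4-dimethylhept-2-ene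
Conditions: HC(OMe)3, MeOH, PPTS (cat.), rt
Reagents that add atoms: trimethyl orthoformate, COC(OC)OC
Why: Acid-catalysed acetalisation with an orthoformate as water scavenger masks the enal so that it survives the Grignard, organocopper and MeMgBr steps.

Step 4
Reactants: 4 (2E)-7-bromo-1,1-dimethoxy-4,4-dimethylhept-2-ene; 5 methyl but-2-ynoate
Product: 9 methyl (2Z,8E)-2-iodo-10,10-dimethoxy-3,7,7-trimethyldeca-2,8-dienoate, via Grignard reagent 6 (not isolated), via alkylcopper reagent 7 (not isolated), via alkenylcopper adduct 8 (not isolated)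
Conditions: Mg, THF, rt; CuBr·SMe2 (1 equiv), THF/Me2S, −45 °C; 5, −78 °C; I2, THF, −78 → 0 °C
Reagents that add atoms: iodine, II
Why: Syn-carbocupration of a 2-alkynoate (conjugate addition of RCu·MgBr2) followed by iodinolysis with retention fixes the tetrasubstituted C9=C10 geometry, tether cis to iodine and C20 methyl cis to the ester, provided the α-cuprio ester is kept at −78 °C until iodine is added.

Step 5
Reactants: 9 methyl (2Z,8E)-2-iodo-10,10-dimethoxy-3,7,7-trimethyldeca-2,8-dienoate
Product: 10 (3Z,9E)-3-iodo-11,11-dimethoxy-2,4,8,8-tetramethylundeca-3,9-dien-2-ol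
Conditions: MeMgBr (3.5 equiv), Et2O/THF, −20 → 0 °C
Reagents that add atoms: methylmagnesium bromide, C[Mg]Br
Why: Double Grignard addition to the ester gives the tertiary carbinol (future C8 with C7 and C17); MeMgBr is not expected to undergo iodine–magnesium exchange with the alkenyl iodide at this temperature, and the acetal is inert.

Step 6
Reactants: 10 (3Z,9E)-3-iodo-11,11-dimethoxy-2,4,8,8-tetramethylundeca-3,9-dien-2-ol
Product: 11 (3Z,9E)-3-iodo-11,11-dimethoxy-2,4,8,8-tetramethylundeca-1,3,9-triene
Conditions: Burgess reagent (1.5 equiv), toluene, 50 °C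
Reagents that add atoms: none
Why: Burgess dehydration (syn-elimination through the sulfamate) can only take a hydrogen from one of the two methyl groups, because C9 carries none, so the isopropenyl group (C7=C8) should form without touching the C9=C10 geometry.

Step 7
Reactants: 12 (R)-methyl hydrogen 3-methylglutarate [(3R)-5-methoxy-3-methyl-5-oxopentanoic acid]
Product: 13 methyl (3R)-5-hydroxy-3-methylpentanoate
Conditions: BH3·SMe2 (1.1 equiv), THF, −10 °C → rt; aqueous work-up
Reagents that add atoms: none
Why: Borane reduces the free carboxylic acid chemoselectively in the presence of the methyl ester (acyloxyborane pathway); C13 is not touched.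

Step 8
Reactants: 13 methyl (3R)-5-hydroxy-3-methylpentanoate
Product: 14 methyl (3S)-5-iodo-3-methylpentanoate
Conditions: I2, PPh3, imidazole, CH2Cl2, 0 °C
Reagents that add atoms: iodine, II
Why: Garegg–Samuelsson (Appel-type) iodination converts the primary alcohol without effect on the stereocentre (the descriptor changes only by priority) and is run at once to forestall lactonisation of the hydroxy ester.

Step 9
Reactants: 11 (3Z,9E)-3-iodo-11,11-dimethoxy-2,4,8,8-tetramethylundeca-1,3,9-triene; 14 methyl (3S)-5-iodo-3-methylpentanoate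
Product: 16 methyl (3R,6E,12E)-14,14-dimethoxy-3,7,11,11-tetramethyl-6-(prop-1-en-2-yl)tetradeca-6,12-dienoate, via alkylzinc iodide 15 (not isolated)
Conditions: 14, Zn dust (activated), LiCl, THF, 30 °C; then 11, Pd(OAc)2 (3 mol %), SPhos (6 mol %), THF, 50 °C
Reagents that add atoms: none
Why: LiCl-mediated zinc insertion gives an ester-tolerant alkylzinc iodide, and Negishi sp2–sp3 cross-coupling proceeds with retention at the alkenyl iodide, so C11 ends up cis to the tether (C1) and C8 cis to the C20 methyl.

Step 10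
Reactants: 16 methyl (3R,6E,12E)-14,14-dimethoxy-3,7,11,11-tetramethyl-6-(prop-1-en-2-yl)tetradeca-6,12-dienoate
Product: 17 methyl (3R,6E,12E)-3,7,11,11-tetramethyl-14-oxo-6-(prop-1-en-2-yl)tetradeca-6,12-dienoate
Conditions: PPTS (0.2 equiv), acetone/H2O 10:1, rt
Reagents that add atoms: water, O
Why: Mild acid hydrolysis of the allylic dimethyl acetal releases the (E)-enal dienophile; methyl ester and diene should tolerate PPTS at room temperature.

Step 11
Reactants: 17 methyl (3R,6E,12E)-3,7,11,11-tetramethyl-14-oxo-6-(prop-1-en-2-yl)tetradeca-6,12-dienoate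
Product: 18 methyl (3R)-5-[(4R,4aR,8aR)-4-formyl-2,5,5,8a-tetramethyl-3,4,4a,5,6,7,8,8a-octahydronaphthalen-1-yl]-3-methylpentanoate
Conditions: (2R,5R)-5-benzyl-2-tert-butyl-3-methylimidazolidin-4-one·TFA (20 mol %), MeCN/H2O 95:5, 0.02 M, 0 °C → rt
Reagents that add atoms: none
Why: The secondary amine condenses with the enal to an (E)-iminium ion (no γ-hydrogen, hence no dienamine), whose lowered LUMO undergoes a concerted, asynchronous intramolecular [4+2] cycloaddition with the C7=C8–C9=C10 diene to form C5–C10 and C6–C7, and hydrolysis returns the catalyst; the closest known reaction is the imidazolidinone-catalysed type-1 intramolecular Diels–Alder reaction of (2E,7E,9E)-deca-2,7,9-trienals to trans-fused octalin carbaldehydes. Ring B (C5–C10) is the six-membered cycloaddition ring and ring A (C1–C5, C10) closes across the four-atom tether C1–C4 through the same C5–C10 bond, the gem-dimethyl group at C4 favouring the folded conformer. C5: the benzyl and tert-butyl groups of the (2R,5R) catalyst cover the Si face of C5 in the iminium ion, so C10 should add to the Re face and C5 becomes R. C10: the tether sits trans to C8 on the diene terminus (outside) and the iminium group is endo, which puts the tether in a chair-like anti arrangement and H-5 trans to CH3-20, hence 10R and a trans ring fusion. C6 (transient): the formyl group ends up trans to C4 because the enal is E. The step needs endo over exo selectivity and reaction at or below room temperature, both expected from iminium activation, so that the 1,5-hydrogen shift of the inside methyl group of the diene and the uncatalysed, unselective cycloaddition do not compete.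

Step 12
Reactants: 18 methyl (3R)-5-[(4R,4aR,8aR)-4-formyl-2,5,5,8a-tetramethyl-3,4,4a,5,6,7,8,8a-octahydronaphthalen-1-yl]-3-methylpentanoate
Product: 19 methyl (3R)-3-methyl-5-[(4aR,8aR)-2,5,5,8a-tetramethyl-3,4,4a,5,6,7,8,8a-octahydronaphthalen-1-yl]pentanoate
Conditions: [Rh(dppp)2]Cl (5 mol %), diglyme, 160 °C, N2 stream
Reagents that add atoms: none
Why: Tsuji–Wilkinson-type rhodium-catalysed decarbonylation (acyl–Rh–H, CO extrusion, C–H reductive elimination) removes the formyl helper and turns C6 into a methylene group, so its configuration is of no consequence.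

Step 13
Reactants: 19 methyl (3R)-3-methyl-5-[(4aR,8aR)-2,5,5,8a-tetramethyl-3,4,4a,5,6,7,8,8a-octahydronaphthalen-1-yl]pentanoate
Product: 20 (3R)-3-methyl-5-[(4aR,8aR)-2,5,5,8a-tetramethyl-3,4,4a,5,6,7,8,8a-octahydronaphthalen-1-yl]pentanoic acid
Conditions: LiOH·H2O (3 equiv), THF/MeOH/H2O, rt; 1 M HCl to pH 3
Reagents that add atoms: lithium hydroxide, [Li+].[OH-]
Why: Saponification of the unhindered methyl ester; no stereocentre is α to the carboxyl group.

Step 14
Reactants: 21 (S)-solketal [(4S)-2,2-dimethyl-1,3-dioxolan-4-yl]methanol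
Product: 22 (4S)-4-{[(4-methoxybenzyl)oxy]methyl}-2,2-dimethyl-1,3-dioxolane
Conditions: NaH, PMBCl, Bu4NI (cat.), DMF, 0 °C → rt
Reagents that add atoms: 4-methoxybenzyl chloride, COc1ccc(CCl)cc1
Why: Williamson etherification protects O-3 of the glycerol as a PMB ether that can later be removed oxidatively under neutral conditions; the stereocentre is untouched.

Step 15
Reactants: 22 (4S)-4-{[(4-methoxybenzyl)oxy]methyl}-2,2-dimethyl-1,3-dioxolane
Product: 23 (2R)-3-[(4-methoxybenzyl)oxy]propane-1,2-diol
Conditions: AcOH/H2O 4:1, 40 °C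
Reagents that add atoms: none
Why: Acid hydrolysis of the isopropylidene acetal; PMB ethers survive aqueous acetic acid.

Step 16
Reactants: 23 (2R)-3-[(4-methoxybenzyl)oxy]propane-1,2-diol
Product: 24 (2S)-2-hydroxy-3-[(4-methoxybenzyl)oxy]propyl acetate
Conditions: AcCl (1.05 equiv), 2,4,6-collidine, CH2Cl2, −78 °C
Reagents that add atoms: acetyl chloride, CC(Cl)=O
Why: Kinetically controlled acylation at −78 °C with collidine as base differentiates the primary from the secondary hydroxyl group of the 1,2-diol.

Step 17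
Reactants: 20 (3R)-3-methyl-5-[(4aR,8aR)-2,5,5,8a-tetramethyl-3,4,4a,5,6,7,8,8a-octahydronaphthalen-1-yl]pentanoic acid; 24 (2S)-2-hydroxy-3-[(4-methoxybenzyl)oxy]propyl acetate
Product: 25 (2S)-1-acetoxy-3-[(4-methoxybenzyl)oxy]propan-2-yl (3R)-3-methyl-5-[(4aR,8aR)-2,5,5,8a-tetramethyl-3,4,4a,5,6,7,8,8a-octahydronaphthalen-1-yl]pentanoate
Conditions: DCC, DMAP (0.1 equiv), CH2Cl2, 0 °C → rt
Reagents that add atoms: none
Why: Steglich esterification acylates the secondary hydroxyl group at low temperature, where the neighbouring acetate should not migrate appreciably and no stereocentre is at risk.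

Step 18
Reactants: 25 (2S)-1-acetoxy-3-[(4-methoxybenzyl)oxy]propan-2-yl (3R)-3-methyl-5-[(4aR,8aR)-2,5,5,8a-tetramethyl-3,4,4a,5,6,7,8,8a-octahydronaphthalen-1-yl]pentanoate
Product: 26 (2S)-1-acetoxy-3-hydroxypropan-2-yl (3R)-3-methyl-5-[(4aR,8aR)-2,5,5,8a-tetramethyl-3,4,4a,5,6,7,8,8a-octahydronaphthalen-1-yl]pentanoate
Conditions: DDQ (1.3 equiv), CH2Cl2/pH 7 phosphate buffer 10:1, 0 °C
Reagents that add atoms: none
Why: Oxidative PMB cleavage with DDQ (benzylic hydride abstraction, hydrolysis of the oxocarbenium ion) in buffered medium frees O-3 without acid or base, which should suppress the 2→3 acyl shift of the 1,2-diacylglycerol.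

**Compound list**

1 | ethyl 5-bromo-2,2-dimethylpentanoate | CCOC(=O)C(C)(C)CCCBr | starting material
2 | 5-bromo-2,2-dimethylpentanal | O=CC(C)(C)CCCBr | intermediate
3 | (2E)-7-bromo-4,4-dimethylhept-2-enal | O=C/C=C/C(C)(C)CCCBr | intermediate
4 | (2E)-7-bromo-1,1-dimethoxy-4,4-dimethylhept-2-ene | COC(OC)/C=C/C(C)(C)CCCBr | intermediate
5 | methyl but-2-ynoate | CC#CC(=O)OC | starting material
6 | [(5E)-7,7-dimethoxy-4,4-dimethylhept-5-en-1-yl]magnesium bromide (Grignard reagent) | COC(OC)/C=C/C(C)(C)CCC[Mg]Br | intermediate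
7 | [(5E)-7,7-dimethoxy-4,4-dimethylhept-5-en-1-yl]copper (alkylcopper reagent, MgBr2 complex) | COC(OC)/C=C/C(C)(C)CCC[Cu] | intermediate
8 | alkenylcopper adduct, copper on C2 cis to the C4 chain of methyl (8E)-10,10-dimethoxy-3,7,7-trimethyldeca-2,8-dienoate | COC(=O)/C([Cu])=C(\C)CCCC(C)(C)/C=C/C(OC)OC | intermediate
9 | methyl (2Z,8E)-2-iodo-10,10-dimethoxy-3,7,7-trimethyldeca-2,8-dienoate | COC(=O)/C(I)=C(\C)CCCC(C)(C)/C=C/C(OC)OC | intermediate
10 | (3Z,9E)-3-iodo-11,11-dimethoxy-2,4,8,8-tetramethylundeca-3,9-dien-2-ol | CC(C)(O)/C(I)=C(\C)CCCC(C)(C)/C=C/C(OC)OC | intermediate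
11 | (3Z,9E)-3-iodo-11,11-dimethoxy-2,4,8,8-tetramethylundeca-1,3,9-triene | C=C(C)/C(I)=C(\C)CCCC(C)(C)/C=C/C(OC)OC | intermediate
12 | (R)-methyl hydrogen 3-methylglutarate | COC(=O)C[C@H](C)CC(=O)O | starting material
13 | methyl (3R)-5-hydroxy-3-methylpentanoate | COC(=O)C[C@H](C)CCO | intermediate
14 | methyl (3S)-5-iodo-3-methylpentanoate | COC(=O)C[C@H](C)CCI | intermediate
15 | [(3S)-5-methoxy-3-methyl-5-oxopentyl]zinc iodide (alkylzinc iodide) | COC(=O)C[C@H](C)CC[Zn]I | intermediate
16 | methyl (3R,6E,12E)-14,14-dimethoxy-3,7,11,11-tetramethyl-6-(prop-1-en-2-yl)tetradeca-6,12-dienoate | C=C(C)/C(CC[C@@H](C)CC(=O)OC)=C(\C)CCCC(C)(C)/C=C/C(OC)OC | intermediate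
17 | methyl (3R,6E,12E)-3,7,11,11-tetramethyl-14-oxo-6-(prop-1-en-2-yl)tetradeca-6,12-dienoate | C=C(C)/C(CC[C@@H](C)CC(=O)OC)=C(\C)CCCC(C)(C)/C=C/C=O | intermediate
18 | methyl (3R)-5-[(4R,4aR,8aR)-4-formyl-2,5,5,8a-tetramethyl-3,4,4a,5,6,7,8,8a-octahydronaphthalen-1-yl]-3-methylpentanoate | COC(=O)C[C@H](C)CCC1=C(C)C[C@@H](C=O)[C@@H]2C(C)(C)CCC[C@@]12C | intermediate
19 | methyl (3R)-3-methyl-5-[(4aR,8aR)-2,5,5,8a-tetramethyl-3,4,4a,5,6,7,8,8a-octahydronaphthalen-1-yl]pentanoate | COC(=O)C[C@H](C)CCC1=C(C)CC[C@@H]2C(C)(C)CCC[C@@]12C | intermediate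
20 | (3R)-3-methyl-5-[(4aR,8aR)-2,5,5,8a-tetramethyl-3,4,4a,5,6,7,8,8a-octahydronaphthalen-1-yl]pentanoic acid | OC(=O)C[C@H](C)CCC1=C(C)CC[C@@H]2C(C)(C)CCC[C@@]12C | intermediate
21 | (S)-solketal, [(4S)-2,2-dimethyl-1,3-dioxolan-4-yl]methanol | CC1(C)OC[C@H](CO)O1 | starting material
22 | (4S)-4-{[(4-methoxybenzyl)oxy]methyl}-2,2-dimethyl-1,3-dioxolane | CC1(C)OC[C@H](COCc2ccc(OC)cc2)O1 | intermediate
23 | (2R)-3-[(4-methoxybenzyl)oxy]propane-1,2-diol | OC[C@H](COCc1ccc(OC)cc1)O | intermediate
24 | (2S)-2-hydroxy-3-[(4-methoxybenzyl)oxy]propyl acetate | CC(=O)OC[C@H](COCc1ccc(OC)cc1)O | intermediate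
25 | (2S)-1-acetoxy-3-[(4-methoxybenzyl)oxy]propan-2-yl (3R)-3-methyl-5-[(4aR,8aR)-2,5,5,8a-tetramethyl-3,4,4a,5,6,7,8,8a-octahydronaphthalen-1-yl]pentanoate | CC(=O)OC[C@H](COCc3ccc(OC)cc3)OC(=O)C[C@H](C)CCC1=C(C)CC[C@@H]2C(C)(C)CCC[C@@]12C | intermediate
26 | (2S)-1-acetoxy-3-hydroxypropan-2-yl (3R)-3-methyl-5-[(4aR,8aR)-2,5,5,8a-tetramethyl-3,4,4a,5,6,7,8,8a-octahydronaphthalen-1-yl]pentanoate | CC(=O)OC[C@H](CO)OC(=O)C[C@H](C)CCC1=C(C)CC[C@@H]2C(C)(C)CCC[C@@]12C | target

**Totals**

Total step count: 18. Longest linear sequence: 13 steps (1–6, 9–13, 17, 18).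

**Steps most likely to fail**

Step 11. The cycloaddition may stall at the hindered C5–C10 bond under iminium catalysis, the amine salt may discriminate the two faces of C5 poorly, or the acid may isomerise the diene. Fallback (auxiliary-controlled, Lewis-acid-promoted intramolecular Diels–Alder reaction of a trienimide): starting from 17, Pinnick oxidation (NaClO2, NaH2PO4, 2-methylbut-2-ene) would give the trienoic acid F1. Its pivaloyl mixed anhydride would acylate lithiated (R)-4-benzyloxazolidin-2-one to the trienimide F2. Me2AlCl (CH2Cl2, −30 °C) would give the endo adduct F3 through the chelated s-cis imide, in which the benzyl group covers the Si face of C5. LiOOH would release the acid F4, DCC coupling with N-hydroxypyridine-2-thione would give the thiohydroxamate ester F5 (used without isolation), and photolysis with t-BuSH (Barton reductive decarboxylation) would come back to the route at 19.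

Step 6. The tertiary allylic sulfamate may ionise instead of eliminating syn, and the resulting allyl cation may lose a proton from C20 or C1 or scramble the C9=C10 geometry. Fallback (ketone methylenation instead of dehydration, replacing steps 5 and 6): starting from 9, Me3Al/MeNH(OMe)·HCl would give the Weinreb amide F6, MeMgBr would give the methyl ketone F7, and Wittig methylenation (Ph3P=CH2, THF, 0 °C) would come back to the route at 11 without any cationic intermediate.

Step 9. Transmetalation and reductive elimination at the tetrasubstituted alkenylpalladium centre may be slow, so that β-hydride elimination of the alkyl group and protodehalogenation take over. Fallback (reversed polarity): starting from 11, iodine–lithium exchange (t-BuLi, Et2O, −78 °C) would give the dienyllithium F8, ZnBr2 would give the dienylzinc bromide F9, and a palladium/tricyclopentylphosphine-catalysed alkyl–alkenyl Negishi coupling with the primary iodide 14 would come back to the route at 16.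

**Further compounds**

F1 | step 11 | (2E,8E,12R)-14-methoxy-4,4,8,12-tetramethyl-14-oxo-9-(prop-1-en-2-yl)tetradeca-2,8-dienoic acid | C=C(C)/C(CC[C@@H](C)CC(=O)OC)=C(\C)CCCC(C)(C)/C=C/C(=O)O
F2 | step 11 | methyl (3R,6E,12E)-14-[(4R)-4-benzyl-2-oxo-1,3-oxazolidin-3-yl]-3,7,11,11-tetramethyl-14-oxo-6-(prop-1-en-2-yl)tetradeca-6,12-dienoate | C=C(C)/C(CC[C@@H](C)CC(=O)OC)=C(\C)CCCC(C)(C)/C=C/C(=O)N1[C@H](Cc2ccccc2)COC1=O
F3 | step 11 | methyl (3R)-5-[(4R,4aR,8aR)-4-{[(4R)-4-benzyl-2-oxo-1,3-oxazolidin-3-yl]carbonyl}-2,5,5,8a-tetramethyl-3,4,4a,5,6,7,8,8a-octahydronaphthalen-1-yl]-3-methylpentanoate | COC(=O)C[C@H](C)CCC1=C(C)C[C@@H](C(=O)N3[C@H](Cc4ccccc4)COC3=O)[C@@H]2C(C)(C)CCC[C@@]12C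
F4 | step 11 | (1R,4aR,8aR)-4-[(3R)-5-methoxy-3-methyl-5-oxopentyl]-3,4a,8,8-tetramethyl-1,2,4a,5,6,7,8,8a-octahydronaphthalene-1-carboxylic acid | COC(=O)C[C@H](C)CCC1=C(C)C[C@@H](C(=O)O)[C@@H]2C(C)(C)CCC[C@@]12C
F5 | step 11 | 2-thioxopyridin-1(2H)-yl ester of F4 (Barton ester) | COC(=O)C[C@H](C)CCC1=C(C)C[C@@H](C(=O)On3ccccc3=S)[C@@H]2C(C)(C)CCC[C@@]12C
F6 | step 6 | (2Z,8E)-2-iodo-N,10,10-trimethoxy-N,3,7,7-tetramethyldeca-2,8-dienamide | CON(C)C(=O)/C(I)=C(\C)CCCC(C)(C)/C=C/C(OC)OC
F7 | step 6 | (3Z,9E)-3-iodo-11,11-dimethoxy-4,8,8-trimethylundeca-3,9-dien-2-one | CC(=O)/C(I)=C(\C)CCCC(C)(C)/C=C/C(OC)OC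
F8 | step 9 | dienyllithium from 11, lithium in place of iodine with retained geometry | C=C(C)/C([Li])=C(\C)CCCC(C)(C)/C=C/C(OC)OC
F9 | step 9 | dienylzinc bromide from F8, zinc in place of lithium with retained geometry | C=C(C)/C([Zn]Br)=C(\C)CCCC(C)(C)/C=C/C(OC)OC
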